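**Plan**

1. Retrosynthesis: the two O–benzyl bonds on ring B are cut last; before that the pyranone (ring C) is opened at C4a–C4, C4–C3 and O1–C2, giving an iodinated ring A arene, carbon monoxide (C4) and a ring B arylacetylene (C2, C3).
2. Enabling feature: ring A (C4a, C5, C6, C7, C8, C8a) bears oxygen on every carbon except C4a, and the oxygens on C5 and C8a are related by the mirror plane through C4a and C7. Iodine therefore has a single site, and either flanking oxygen can become O1 with the same result.
3. Forward, ring A piece: phloroglucinol triacetate → tribenzyl ether → dibromide → dimethoxy compound → free triol → iodotriol → iodotriol triacetate.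
4. Forward, ring B piece: 3,5-dihydroxy-4-methoxybenzoic acid → benzyl ester/ethers → alcohol → aldehyde → terminal alkyne.
5. Ring C is the only ring built; it closes in the three-component carbonylative annulation, after which hydrogenolysis frees the ring B phenols.
6. Stereochemistry: the target has no stereocentre and no configured double bond, so nothing has to be set.

Key step: step 11

Remark on the chemistry: the iodotriol is taken into the annulation as its triacetate. The two acetates beside iodine stay equivalent, so the symmetry argument is unchanged, and diethylamine removes all three acetyl groups in the same flask. Benzene-1,3,5-triyl triacetate (one acetylation away from phloroglucinol) and 3,5-dihydroxy-4-methoxybenzoic acid are assumed to be purchasable.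

**Route**

Step 1
Reactants: 1 benzene-1,3,5-triyl triacetate
Product: 2 1,3,5-tris(benzyloxy)benzene
Conditions: NaH (6.5 equiv), BnCl (3.3 equiv), DMF, 0 °C; H2O (3 equiv) added slowly; then rt
Reagents that add atoms: benzyl chloride, ClCc1ccccc1
Why: Williamson ether synthesis on phenoxides that are released one at a time by in-situ saponification of the aryl acetates, which keeps free phloroglucinol low and so should suppress C-benzylation.

Step 2
Reactants: 2 1,3,5-tris(benzyloxy)benzene
Product: 3 1,3,5-tris(benzyloxy)-2,4-dibromobenzene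
Conditions: NBS (2.05 equiv), CH2Cl2, 0 °C, dark
Reagents that add atoms: N-bromosuccinimide, O=C1CCC(=O)N1Br
Why: Electrophilic aromatic bromination of a ring whose three CH positions are equivalent and each activated by three alkoxy groups; each bromine deactivates and crowds the ring, so two equivalents should stop at the dibromide.

Step 3
Reactants: 3 1,3,5-tris(benzyloxy)-2,4-dibromobenzene
Product: 4 1,3,5-tris(benzyloxy)-2,4-dimethoxybenzene
Conditions: NaOMe (excess), CuBr (0.3 equiv), MeOH/DMF, 110 °C, sealed vessel
Reagents that add atoms: sodium methoxide, [Na+].[O-]C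
Why: Copper-catalysed Ullmann-type methoxylation of aryl bromides; the two carbon–bromine bonds are the only electrophilic sites and benzyl aryl ethers are inert to methoxide.

Step 4
Reactants: 4 1,3,5-tris(benzyloxy)-2,4-dimethoxybenzene
Product: 5 2,4-dimethoxybenzene-1,3,5-triol
Conditions: H2 (1 atm), 10% Pd/C, EtOAc/MeOH, rt; filtered and concentrated under argon
Reagents that add atoms: none
Why: Catalytic hydrogenolysis of benzyl aryl ethers; no halogen or other reducible group is present and the methyl ethers are untouched.

Step 5
Reactants: 5 2,4-dimethoxybenzene-1,3,5-triol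
Product: 6 2-iodo-4,6-dimethoxybenzene-1,3,5-triol
Conditions: I2 (1.05 equiv), NaHCO3, THF/H2O, 0 °C, under argon
Reagents that add atoms: iodine, II
Why: Electrophilic aromatic iodination of a phloroglucinol under bicarbonate buffering; only one ring CH remains, it is ortho, ortho and para to the three hydroxyls, and the 1,3,5-arrangement of the hydroxyls offers no quinone to which iodine could oxidise the ring.

Step 6
Reactants: 6 2-iodo-4,6-dimethoxybenzene-1,3,5-triol
Product: 7 2-iodo-4,6-dimethoxybenzene-1,3,5-triyl triacetate
Conditions: Ac2O, pyridine, DMAP (cat.), CH2Cl2, 0 °C to rt (crude 6 used at once)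
Reagents that add atoms: acetic anhydride, CC(=O)OC(C)=O
Why: DMAP-catalysed O-acylation of the three phenols, which turns the air-sensitive iodotriol into a storable, less electron-rich triacetate in which the two acetates flanking iodine are still equivalent.

Step 7
Reactants: 8 3,5-dihydroxy-4-methoxybenzoic acid
Product: 9 benzyl 3,5-bis(benzyloxy)-4-methoxybenzoate
Conditions: BnBr (3.3 equiv), K2CO3, DMF, 60 °C
Reagents that add atoms: benzyl bromide, BrCc1ccccc1
Why: Williamson O-alkylation of both phenoxides and SN2 esterification of the carboxylate in one operation.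

Step 8
Reactants: 9 benzyl 3,5-bis(benzyloxy)-4-methoxybenzoate
Product: 10 [3,5-bis(benzyloxy)-4-methoxyphenyl]methanol
Conditions: LiAlH4, THF, 0 °C to rt; then H2O, aq. NaOH
Reagents that add atoms: none
Why: Hydride reduction of the ester to the primary alcohol with LiAlH4; aryl benzyl and aryl methyl ethers are inert.

Step 9
Reactants: 10 [3,5-bis(benzyloxy)-4-methoxyphenyl]methanol
Product: 11 3,5-bis(benzyloxy)-4-methoxybenzaldehyde
Conditions: PhI(OAc)2 (1.1 equiv), TEMPO (10 mol%), CH2Cl2, rt
Reagents that add atoms: none
Why: TEMPO-catalysed oxidation of a benzylic alcohol with PhI(OAc)2 as terminal oxidant, which stops at the aldehyde and leaves the ethers alone.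

Step 10
Reactants: 11 3,5-bis(benzyloxy)-4-methoxybenzaldehyde
Product: 12 1,3-bis(benzyloxy)-5-ethynyl-2-methoxybenzene
Conditions: dimethyl (1-diazo-2-oxopropyl)phosphonate, K2CO3, MeOH, 0 °C to rt
Reagents that add atoms: dimethyl (1-diazo-2-oxopropyl)phosphonate, COP(=O)(OC)C(=[N+]=[N-])C(C)=O
Why: Seyferth–Gilbert homologation in its Ohira–Bestmann form, in which methanolysis of the acetyl group releases dimethyl (diazomethyl)phosphonate that converts the non-enolisable aldehyde into the terminal alkyne with loss of N2.

Step 11
Reactants: 7 2-iodo-4,6-dimethoxybenzene-1,3,5-triyl triacetate; 12 1,3-bis(benzyloxy)-5-ethynyl-2-methoxybenzene; 13 carbon monoxide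
Product: 17 2-[3,5-bis(benzyloxy)-4-methoxyphenyl]-5,7-dihydroxy-6,8-dimethoxy-4H-chromen-4-one, via ynone triacetate 14 (not isolated), via enaminone phenol 15 (not isolated), via flavone diacetate 16 (not isolated)
Conditions: PdCl2(PPh3)2 (5 mol%), dppp (5 mol%), thiourea (5 mol%), CO (1 atm), Et2NH (solvent), DBU (2 equiv), 40 °C; then more Et2NH, 45 °C
Reagents that add atoms: none
Why: Zerovalent palladium, generated from PdCl2(PPh3)2 and carried by dppp and thiourea, inserts into the carbon–iodine bond of 7, CO inserts to give the aroyl–palladium species, and alkyne 12, deprotonated by the amine on palladium, is coupled by reductive elimination to ynone 14, which creates C4a–C4 and C4–C3. Diethylamine then adds to the triple bond of 14 and removes one of the two equivalent acetates beside the ketone to give enaminone 15, whose phenoxide attacks the amine-bearing carbon and expels diethylamine (O1–C2) to give flavone diacetate 16, and aminolysis of the two remaining acetates ends at 17. The closest known reaction type is the palladium-catalysed carbonylative annulation of o-iodophenols and of their acetates with terminal alkynes in diethylamine to give flavones. The pyranone (ring C) closes in the 6-endo mode by addition–elimination at the enaminone β-carbon, and no stereocentre is formed. The step needs CO insertion to outrun direct alkynylation and 6-endo to outrun 5-exo (aurone) closure: the two ortho acetoxy groups crowd the aryl–palladium species so that small CO enters before the alkyne, copper is left out so that no copper acetylide feeds the carbonyl-free path, and the acetates keep the phenol masked until the amine has converted the ynone into the enaminone. Which flanking oxygen becomes O1 does not matter, because the mirror plane of 7 through C4a and C7 makes the two identical, and the other one ends as the chelated 5-OH.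

Step 12
Reactants: 17 2-[3,5-bis(benzyloxy)-4-methoxyphenyl]-5,7-dihydroxy-6,8-dimethoxy-4H-chromen-4-one
Product: 18 2-(3,5-dihydroxy-4-methoxyphenyl)-5,7-dihydroxy-6,8-dimethoxy-4H-chromen-4-one
Conditions: H2 (1 atm), 10% Pd/C, THF/MeOH, rt, stopped when the benzyl ethers are consumed
Reagents that add atoms: none
Why: Catalytic hydrogenolysis of the two benzyl aryl ethers; the conjugated C2–C3 double bond of the chromone is reduced far more slowly at one atmosphere, so the reaction can be halted at the target.

**Compound list**

1 | benzene-1,3,5-triyl triacetate (phloroglucinol triacetate) | CC(=O)Oc1cc(OC(C)=O)cc(OC(C)=O)c1 | starting material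
2 | 1,3,5-tris(benzyloxy)benzene | c1ccc(COc2cc(OCc3ccccc3)cc(OCc3ccccc3)c2)cc1 | intermediate
3 | 1,3,5-tris(benzyloxy)-2,4-dibromobenzene | Brc1c(OCc2ccccc2)cc(OCc2ccccc2)c(Br)c1OCc1ccccc1 | intermediate
4 | 1,3,5-tris(benzyloxy)-2,4-dimethoxybenzene | COc1c(OCc2ccccc2)cc(OCc2ccccc2)c(OC)c1OCc1ccccc1 | intermediate
5 | 2,4-dimethoxybenzene-1,3,5-triol | COc1c(O)cc(O)c(OC)c1O | intermediate
6 | 2-iodo-4,6-dimethoxybenzene-1,3,5-triol | COc1c(O)c(I)c(O)c(OC)c1O | intermediate
7 | 2-iodo-4,6-dimethoxybenzene-1,3,5-triyl triacetate | COc1c(OC(C)=O)c(I)c(OC(C)=O)c(OC)c1OC(C)=O | intermediate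
8 | 3,5-dihydroxy-4-methoxybenzoic acid | COc1c(O)cc(C(=O)O)cc1O | starting material
9 | benzyl 3,5-bis(benzyloxy)-4-methoxybenzoate | COc1c(OCc2ccccc2)cc(C(=O)OCc2ccccc2)cc1OCc1ccccc1 | intermediate
10 | [3,5-bis(benzyloxy)-4-methoxyphenyl]methanol | COc1c(OCc2ccccc2)cc(CO)cc1OCc1ccccc1 | intermediate
11 | 3,5-bis(benzyloxy)-4-methoxybenzaldehyde | COc1c(OCc2ccccc2)cc(C=O)cc1OCc1ccccc1 | intermediate
12 | 1,3-bis(benzyloxy)-5-ethynyl-2-methoxybenzene | C#Cc1cc(OCc2ccccc2)c(OC)c(OCc2ccccc2)c1 | intermediate
13 | carbon monoxide | [C-]#[O+] | starting material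
14 | 2-{3-[3,5-bis(benzyloxy)-4-methoxyphenyl]prop-2-ynoyl}-4,6-dimethoxybenzene-1,3,5-triyl triacetate (ynone triacetate) | COc1c(OC(C)=O)c(C(=O)C#Cc2cc(OCc3ccccc3)c(OC)c(OCc3ccccc3)c2)c(OC(C)=O)c(OC)c1OC(C)=O | intermediate (not isolated)
15 | 4-{(2E)-3-[3,5-bis(benzyloxy)-4-methoxyphenyl]-3-(diethylamino)prop-2-enoyl}-5-hydroxy-2,6-dimethoxy-1,3-phenylene diacetate (enaminone phenol; the geometry of this push–pull alkene is of no consequence) | CCN(CC)/C(=C/C(=O)c1c(O)c(OC)c(OC(C)=O)c(OC)c1OC(C)=O)c1cc(OCc2ccccc2)c(OC)c(OCc2ccccc2)c1 | intermediate (not isolated)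
16 | 2-[3,5-bis(benzyloxy)-4-methoxyphenyl]-6,8-dimethoxy-4-oxo-4H-chromene-5,7-diyl diacetate (flavone diacetate) | COc1c(OCc2ccccc2)cc(-c2cc(=O)c3c(OC(C)=O)c(OC)c(OC(C)=O)c(OC)c3o2)cc1OCc1ccccc1 | intermediate (not isolated)
17 | 2-[3,5-bis(benzyloxy)-4-methoxyphenyl]-5,7-dihydroxy-6,8-dimethoxy-4H-chromen-4-one | COc1c(OCc2ccccc2)cc(-c2cc(=O)c3c(O)c(OC)c(O)c(OC)c3o2)cc1OCc1ccccc1 | intermediate
18 | 2-(3,5-dihydroxy-4-methoxyphenyl)-5,7-dihydroxy-6,8-dimethoxy-4H-chromen-4-one | COc1c(O)cc(-c2cc(=O)c3c(O)c(OC)c(O)c(OC)c3o2)cc1O | target

**Summary**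

Total step count: 12.
Longest linear sequence: 8 steps (steps 1–6, 11 and 12). The ring B branch (steps 7–10) joins at step 11.

**Steps most likely to fail**

Step 11 (carbonylative annulation). The flanking acetates may be lost to the amine before oxidative addition, leaving a phenoxide-rich iodide that inserts slowly and is lost by protodeiodination. Direct alkynylation may also outrun CO insertion and lead on to a benzofuran. The fallback sets out from 4 and 12 and builds the same ynone skeleton without palladium. Vilsmeier–Haack formylation of 4 (POCl3, DMF) at its single ring CH should give 2,4,6-tris(benzyloxy)-3,5-dimethoxybenzaldehyde F1. The lithium acetylide of 12 (n-BuLi, THF, −78 °C) should add to it to give racemic 1-[2,4,6-tris(benzyloxy)-3,5-dimethoxyphenyl]-3-[3,5-bis(benzyloxy)-4-methoxyphenyl]prop-2-yn-1-ol F2. MnO2 in CH2Cl2 should oxidise this to 1-[2,4,6-tris(benzyloxy)-3,5-dimethoxyphenyl]-3-[3,5-bis(benzyloxy)-4-methoxyphenyl]prop-2-yn-1-one F3. BCl3 with pentamethylbenzene in CH2Cl2 at −78 °C should then remove all five benzyl groups to give 3-(3,5-dihydroxy-4-methoxyphenyl)-1-(2,4,6-trihydroxy-3,5-dimethoxyphenyl)prop-2-yn-1-one F4. Diethylamine in ethanol should close F4 in the 6-endo sense through its enaminone, with either of the two equivalent ortho hydroxyls. This sequence bypasses 17 and comes back to the route at 18.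

Step 3 (double methoxylation). Methoxide can act as a hydride donor at the metal, so reductive loss of bromine may compete, and the second substitution may stall on the more electron-rich, doubly flanked ring. The fallback sets out from 3 and forms the carbon–oxygen bonds with hydroxide, which has no β-hydrogen to give up. Pd2(dba)3, tBuXPhos and KOH in 1,4-dioxane/H2O at 100 °C should give 2,4,6-tris(benzyloxy)benzene-1,3-diol F5. O-Methylation with MeI and K2CO3 in acetone then comes back to the route at 4.

Step 5 (iodination of the free triol). The electron-rich triol may be degraded oxidatively by iodine or air, and the free iodotriol may lose iodine during isolation. The fallback sets out from 4 and places iodine before the phenols are unmasked. NIS with catalytic TFA in MeCN at 0 °C should give 1,3,5-tris(benzyloxy)-2-iodo-4,6-dimethoxybenzene F6. BCl3 with pentamethylbenzene in CH2Cl2 at −78 °C should then cleave the three benzyl ethers without touching the methyl ethers or the iodide. This comes back to the route at 6, which is acetylated at once as in step 6.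

**Further compounds**

F1 | step 11 | 2,4,6-tris(benzyloxy)-3,5-dimethoxybenzaldehyde | COc1c(OCc2ccccc2)c(C=O)c(OCc2ccccc2)c(OC)c1OCc1ccccc1
F2 | step 11 | 1-[2,4,6-tris(benzyloxy)-3,5-dimethoxyphenyl]-3-[3,5-bis(benzyloxy)-4-methoxyphenyl]prop-2-yn-1-ol (racemic) | COc1c(OCc2ccccc2)c(C(O)C#Cc2cc(OCc3ccccc3)c(OC)c(OCc3ccccc3)c2)c(OCc2ccccc2)c(OC)c1OCc1ccccc1
F3 | step 11 | 1-[2,4,6-tris(benzyloxy)-3,5-dimethoxyphenyl]-3-[3,5-bis(benzyloxy)-4-methoxyphenyl]prop-2-yn-1-one | COc1c(OCc2ccccc2)c(C(=O)C#Cc2cc(OCc3ccccc3)c(OC)c(OCc3ccccc3)c2)c(OCc2ccccc2)c(OC)c1OCc1ccccc1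
F4 | step 11 | 3-(3,5-dihydroxy-4-methoxyphenyl)-1-(2,4,6-trihydroxy-3,5-dimethoxyphenyl)prop-2-yn-1-one | COc1c(O)cc(C#CC(=O)c2c(O)c(OC)c(O)c(OC)c2O)cc1O
F5 | step 3 | 2,4,6-tris(benzyloxy)benzene-1,3-diol | Oc1c(OCc2ccccc2)cc(OCc2ccccc2)c(O)c1OCc1ccccc1
F6 | step 5 | 1,3,5-tris(benzyloxy)-2-iodo-4,6-dimethoxybenzene | COc1c(OCc2ccccc2)c(I)c(OCc2ccccc2)c(OC)c1OCc1ccccc1
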